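Leave grey and red stirring until 80 min, and spend no material on drying them.

in all of them: electrophile 0.31 M; nucleophile 0.465 M; free base 0.372 M

| run | protic impurity | remark | time |
|---|---|---|---|
| maple | 0.034 M | run made earlier |  |
| ash | 0.047 M | run made earlier |  |
| elm | 0.063 M | run made earlier |  |
| grey | 0.0310 M |  | 80 min |
| red | 0.0770 M |  | 80 min |

| run | time / min | electrophile / % | target / % |
|---|---|---|---|
| maple | 5.00 | 95.6 | 4.5 |
| maple | 15.0 | 87.6 | 12.0 |
| maple | 25.0 | 81.9 | 18.5 |
| maple | 40.0 | 73.9 | 26.0 |
| ash | 10.0 | 91.8 | 8.1 |
| ash | 20.0 | 84.5 | 15.6 |
| ash | 30.0 | 78.9 | 21.1 |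
| ash | 40.0 | 73.8 | 26.1 |
| elm | 10.0 | 91.5 | 8.0 |
| elm | 20.0 | 84.1 | 14.6 |
| elm | 30.0 | 78.9 | 21.0 |
| elm | 40.0 | 73.9 | 25.9 |

(scatter of a reading: 0.3 percentage points)



- which of these there is most of at the end, counted by the electrophile in it, grey (electrophile / target)
- which of these there is most of at the end, counted by the electrophile in it, red (electrophile / target)
- how much there is at the end of the one of these that leads, in percent of the electrophile charged: grey
- how much there is at the end of the one of these that leads, in percent of the electrophile charged: red

Here is why. Maple, ash and elm run from 0.034 M to 0.063 M of protic impurity, yet at 40.0 min their electrophile reads 73.9 %, 73.8 % and 73.9 %, with a scatter of 0.3 percentage points. So I count the impurity as leaving the electrophile alone, although grey lies below that range and red above it.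

The drift matters more. I compare the ash run's first-order loss of electrophile in two equal windows, up to 20.0 min and then on to 40.0 min:

later / earlier = 0.804

The nucleophile left in those windows gives 0.908 for one nucleophile spent per electrophile and 0.805 for two. The reading lies closer to two, so I take two. Nucleophile is then the limiting reagent, since 0.465 M is less than the 0.620 M needed.

With two spent, the difference 2·c(electrophile) − c(nucleophile) stays constant. So, for a rate proportional to c(electrophile)·c(nucleophile), ln r, with r = c(nucleophile)/c(electrophile), falls steadily, at a pace I call the ratio's fall rate. For grey and red I reckon: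

r at the start = 1.50

electrophile at 40.0 min = 73.9 %, so r = 1.32

fall rate = 0.00314 min⁻¹

r at 80 min = 1.17, so electrophile = 60.0 %

The forecast names electrophile for grey and electrophile for red, at 57 % and 57 %: “so electrophile still leads”. My figure lies higher, with the same leader.

    electrophile + nucleophile → acid set free + target (k = 3.35 × 10⁻⁴ M⁻¹ s⁻¹)
    nucleophile + acid set free ⇌ protonated nucleophile, settled at all times (K = 4800 M⁻¹)
    protic impurity + free base → quenched reagent (k = 0.0249 M⁻¹ s⁻¹)
    acid set free + free base ⇌ salt of the base, settled at all times (K = 5.90 M⁻¹)

Grey and red both end at 60.2 % electrophile, and the forecast held. At 80 min, grey holds 0.123 M of protonated nucleophile, about as much as its target, 0.123 M. Carried on to 800 min in red, the fall rate gives electrophile 26.6 %, and red then holds 25.9 %.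

(Readings and results stem from a simulated flask for an exercise.)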